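The earlier runs and the new flask are simulated with made-up constants.

In the larch run, at 60.0 min, target and isomer of the product together read 34.0% of the starting material charged, and in the birch run 58.0%. Your flask stands between them in partner.

in all of them: starting material 0.050 M; catalyst 20 mol%

|  | partner | remark | time |
|---|---|---|---|
| larch | 1 equiv | run made earlier |  |
| birch | 2.2 equiv | run made earlier |  |
| flask | 1.50 equiv |  | 1.0 h |

- larch (time / min: target / %, isomer of the product / %): 12.0: 16, 4; 25.0: 21, 7; 40.0: 21, 15; 50.0: 19, 12; 60.0: 17, 17
- birch (time / min: target / %, isomer of the product / %): 12.0: 30, 2; 25.0: 35, 12; 40.0: 38, 19; 50.0: 36, 23; 60.0: 33, 25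

(standard deviation of a reading: 1.5 percentage points)

- ratio of target to isomer of the product at 20 s
- ratio of target to isomer of the product at 1.0 h

- the numbers in the tables scatter by 1.5 percentage points (one standard deviation)
- a reading or a percentage of target counts all its forms, free or not

Starting material is the smaller charge in your flask, 0.050 M against 0.0750 M of partner, so write its balance. Divide the converted share by the share of starting material left and by the equivalents of partner left, counting one spent per conversion. Larch gives 0.781 and birch 0.852, and their mean 0.816 is the one-hour quotient, a book-keeping figure for this concentration and loading, not an equilibrium constant.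

When you come at 1.0 h, I reckon the quotient puts 45.9% converted. Interpolating by equivalents between the larch and birch ratios gives me target over isomer of 1.13. Don't let the flask stand longer than it must: in birch, target read 38% at 40.0 min but 33% at 60.0 min, while isomer kept rising. For 20 s I have a rough floor, birch's first ratio of 15.0. The forecast says 400 and 1.2, the latter above mine, and warns of the first that “a small direct leak would lower it sharply”.

    starting material + partner ⇌ target (K = 30.0 L mol⁻¹, k = 0.00640 L mol⁻¹ s⁻¹)
    starting material + partner ⇌ isomer of the product (K = 44.0 L mol⁻¹, k = 9.55 × 10⁻⁵ L mol⁻¹ s⁻¹)
    target + catalyst ⇌ isomer of the product + catalyst, rate k3*[catalyst]*[target] forward; the back reaction follows from the equilibrium constant (k = 0.0572 L mol⁻¹ s⁻¹)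
    partner + target ⇌ idle adduct, settled at all times (K = 10.7 L mol⁻¹)
    partner → decomposed reagent (k = 2.41 × 10⁻⁴ s⁻¹)

The flask gives 55.2 at 20 s, below the forecast, and 1.18 at 1.0 h. Just after the start, the forward step to target runs 67 times the forward step to isomer. At 1.0 h, target 25.1% and isomer 21.3% make 46.4% against the quotient's 45.9%. Partner in the flask is then down to 0.0185 M against 0.0268 M of starting material, with 0.0312 M of decomposed reagent formed. In the neighbour with 0.380 equiv of partner, partner is the smaller charge, and the same quotient gives 15.5% converted, so 84.5% of the starting material left; that flask holds 86%.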